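**Strategy.** The dihydropyran ring of the chroman (O1, C2, C3, C4, C4a, C8a) is disconnected across O1–C2 and C3–C4. O1–C8a–C4a–C4 is read as an ortho-quinone methide of the isovalerylphloroglucinol ring, and C2–C3 as the (E)-alkene of a 3-methylbutenyl diformylphloroglucinol, whose trihydroxyaryl group stabilises positive charge at C2. One chiral phosphoric acid-catalysed oxa-[4+2] cycloaddition forms C3–C4, closes the ring through O1–C2 and sets both stereocentres, trans from the (E)-alkene. Its precursors are a salicyl alcohol in which the two hydroxyls ortho to the ketone are allyl-blocked, so that only the para oxygen can become O1, and an unprotected ortho-hydroxystyrene. Deallylation then gives the target.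

Key step: step 10

Assumption (remark on the chemistry): the sense of induction of the phosphoric acid cannot be read from the structures alone. The route is written with the (R) acid; the (S) acid is taken instead if a pilot run shows the opposite sense. Chroman numbering (O1, C2, C3, C4, C4a, C5 to C8, C8a) is used for the target; it is (2R,3S), trans.

**Step 1**
Reactants: 1 phloroglucinol (benzene-1,3,5-triol); 2 3-methylbutanoyl chloride
Product: 3 3-methyl-1-(2,4,6-trihydroxyphenyl)butan-1-one
Conditions: AlCl3 (3.5 equiv), PhNO2, rt to 60 °C; then ice/aq. HCl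
Reagents that add atoms: none
Why: Friedel–Crafts C-acylation of the symmetrical triol; the first acyl group deactivates the ring, so mono-acylation should dominate with one equivalent of 2.

**Step 2**
Reactants: 3 3-methyl-1-(2,4,6-trihydroxyphenyl)butan-1-one
Product: 4 1-[2,6-dihydroxy-4-(methoxymethoxy)phenyl]-3-methylbutan-1-one
Conditions: MOMCl (1.05 equiv), i-Pr2NEt (1.2 equiv), CH2Cl2, 0 °C
Reagents that add atoms: chloromethyl methyl ether, COCCl
Why: Williamson-type O-alkylation with a limiting amount of electrophile; the para hydroxyl is the most acidic, is unhindered and is not chelated to the ketone, so it should react first.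

**Step 3**
Reactants: 4 1-[2,6-dihydroxy-4-(methoxymethoxy)phenyl]-3-methylbutan-1-one
Product: 5 1-[4-(methoxymethoxy)-2,6-bis(prop-2-en-1-yloxy)phenyl]-3-methylbutan-1-one
Conditions: allyl bromide (3 equiv), K2CO3 (4 equiv), DMF, 50 °C
Reagents that add atoms: allyl bromide, C=CCBr
Why: Williamson etherification of both hydroxyls that flank the ketone; with K2CO3 in a dipolar aprotic solvent O-allylation should prevail over C-allylation.

**Step 4**
Reactants: 5 1-[4-(methoxymethoxy)-2,6-bis(prop-2-en-1-yloxy)phenyl]-3-methylbutan-1-one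
Product: 6 1-[4-hydroxy-2,6-bis(prop-2-en-1-yloxy)phenyl]-3-methylbutan-1-one
Conditions: HCl (cat.), MeOH, 45 °C
Reagents that add atoms: none
Why: Acid-catalysed transacetalisation removes the methoxymethyl group as dimethoxymethane, while the allyl ethers and the hindered ketone are inert; the product is symmetrical and has one free phenol.

**Step 5**
Reactants: 6 1-[4-hydroxy-2,6-bis(prop-2-en-1-yloxy)phenyl]-3-methylbutan-1-one
Product: 8 1-[4-hydroxy-3-(hydroxymethyl)-2,6-bis(prop-2-en-1-yloxy)phenyl]-3-methylbutan-1-one, via benzodioxaborin 7 (not isolated)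
Conditions: PhB(OH)2 (1.1 equiv), (CH2O)n, EtCO2H (cat.), toluene, 100 °C, 4 Å MS; then pinacol, THF, rt
Reagents that add atoms: formaldehyde (from paraformaldehyde), C=O; phenylboronic acid, OB(O)c1ccccc1 (held only in 7)
Why: Boronate-templated ortho-hydroxymethylation of a phenol: the aryl boronate delivers one formaldehyde to a position ortho to the only free hydroxyl (both are equivalent), and diol exchange then releases the salicyl alcohol.

**Step 6**
Reactants: 1 phloroglucinol
Product: 10 2,4,6-trihydroxybenzene-1,3-dicarbaldehyde, via bis(iminium) salt 9 (not isolated)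
Conditions: POCl3 (2.3 equiv), DMF (2.3 equiv), dioxane, 0 °C to rt; then H2O, 60 °C
Reagents that add atoms: N,N-dimethylformamide, CN(C)C=O; water, O
Why: Vilsmeier–Haack formylation; two formyl groups should enter readily, while the last position of the doubly deactivated ring stays free.

**Step 7**
Reactants: 10 2,4,6-trihydroxybenzene-1,3-dicarbaldehyde
Product: 11 2,4,6-trihydroxy-5-iodobenzene-1,3-dicarbaldehyde
Conditions: NIS (1.05 equiv), DMF, 0 °C to rt
Reagents that add atoms: N-iodosuccinimide, O=C1CCC(=O)N1I
Why: Electrophilic aromatic iodination at the single remaining ring position, which is still activated by three hydroxyls.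

**Step 8**
Reactants: 12 3-methylbut-1-yne
Product: 13 4,4,5,5-tetramethyl-2-[(1E)-3-methylbut-1-en-1-yl]-1,3,2-dioxaborolane
Conditions: HBpin (1.0 equiv), Cp2Zr(H)Cl (5 mol %), Et3N (10 mol %), neat, 60 °C, sealed tube
Reagents that add atoms: pinacolborane, CC1(C)OBOC1(C)C
Why: Zirconocene hydrochloride-catalysed hydroboration of a terminal alkyne; syn, anti-Markovnikov addition should give the (E)-alkenylboronate only.

**Step 9**
Reactants: 11 2,4,6-trihydroxy-5-iodobenzene-1,3-dicarbaldehyde; 13 4,4,5,5-tetramethyl-2-[(1E)-3-methylbut-1-en-1-yl]-1,3,2-dioxaborolane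
Product: 14 2,4,6-trihydroxy-5-[(1E)-3-methylbut-1-en-1-yl]benzene-1,3-dicarbaldehyde
Conditions: Pd(OAc)2 (5 mol %), SPhos (10 mol %), K3PO4 (6 equiv), dioxane/H2O, 60 °C; then cold dilute HCl
Reagents that add atoms: none
Why: Suzuki–Miyaura coupling of the unprotected aryl iodide (present as its phenoxide) with retention of the (E)-geometry; the electron-rich biarylphosphine should support oxidative addition into the hindered C–I bond.

**Step 10**
Reactants: 8 1-[4-hydroxy-3-(hydroxymethyl)-2,6-bis(prop-2-en-1-yloxy)phenyl]-3-methylbutan-1-one; 14 2,4,6-trihydroxy-5-[(1E)-3-methylbut-1-en-1-yl]benzene-1,3-dicarbaldehyde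
Product: 16 2,4,6-trihydroxy-5-[(2R,3S)-6-(3-methylbutanoyl)-3-(propan-2-yl)-5,7-bis(prop-2-en-1-yloxy)-3,4-dihydro-2H-chromen-2-yl]benzene-1,3-dicarbaldehyde, via ortho-quinone methide 15 (not isolated)
Conditions: (R)-TRIP [(R)-3,3'-bis(2,4,6-triisopropylphenyl)-1,1'-binaphthyl-2,2'-diyl hydrogen phosphate] (10 mol %), 5 Å MS, CH2Cl2, 0 °C to rt; 8 added slowly to 14 (1.5 equiv)
Reagents that add atoms: none
Why: The phosphoric acid dehydrates the electron-rich salicyl alcohol 8 to the ortho-quinone methide 15 and holds it by hydrogen bonding while its phosphoryl oxygen binds an ortho hydroxyl of 14, so that the nucleophilic β-carbon of the styrene adds to the methide CH2 (C3–C4) and the quinone methide oxygen closes onto the benzylic carbon (O1–C2) in an asynchronous inverse-electron-demand oxa-[4+2] cycloaddition; in the stepwise limit this is a Michael addition followed by 6-exo-trig oxa-Michael closure onto the transient quinone methide of the diformylphloroglucinol ring. The closest known reaction type is the chiral phosphoric acid-catalysed [4+2] cycloaddition of ortho-quinone methides, generated in situ from ortho-hydroxybenzyl alcohols, with ortho-hydroxystyrenes, together with the uncatalysed cycloaddition of phloroglucinol quinone methides with alkenylphloroglucinols; what is new here is only the substrate pair, in which the methide carbon is unsubstituted. The six-membered dihydropyran ring is the only ring closed. The trans relation of C2 and C3 follows from suprafacial addition to the (E)-alkene and is also the diequatorial, thermodynamically preferred arrangement, and the absolute sense (2R,3S) should be set by the chiral acid, which differentiates the two faces of the bound styrene. Regiochemistry at oxygen is secured by the allyl ethers, which leave the oxygen para to the ketone as the only one able to form the quinone methide, and the orientation (O1 to the aryl-bearing carbon) by the polarity of the partners. Cross- over self-reaction is favoured by slow addition of 8 to an excess of 14 at low temperature, where 14 should not tautomerise to its own quinone methide.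

**Step 11**
Reactants: 16 2,4,6-trihydroxy-5-[(2R,3S)-6-(3-methylbutanoyl)-3-(propan-2-yl)-5,7-bis(prop-2-en-1-yloxy)-3,4-dihydro-2H-chromen-2-yl]benzene-1,3-dicarbaldehyde
Product: 17 2,4,6-trihydroxy-5-[(2R,3S)-5,7-dihydroxy-6-(3-methylbutanoyl)-3-(propan-2-yl)-3,4-dihydro-2H-chromen-2-yl]benzene-1,3-dicarbaldehyde (target)
Conditions: Pd(PPh3)4 (5 mol %), sodium p-toluenesulfinate p-TolSO2Na (2.5 equiv), THF/MeOH, rt; then aq. HCl to pH 3
Reagents that add atoms: none
Why: Tsuji–Trost deallylation: zerovalent palladium ionises both aryl allyl ethers to π-allyl complexes that the soft sulfinate traps irreversibly; the near-neutral, room-temperature conditions should leave the aldehydes, the ketone and the benzylic C2–O1 ether, and hence both stereocentres, untouched.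

**Compound list**
1 | phloroglucinol (benzene-1,3,5-triol) | Oc1cc(O)cc(O)c1 | starting material
2 | 3-methylbutanoyl chloride | CC(C)CC(=O)Cl | starting material
3 | 3-methyl-1-(2,4,6-trihydroxyphenyl)butan-1-one | CC(C)CC(=O)c1c(O)cc(O)cc1O | intermediate
4 | 1-[2,6-dihydroxy-4-(methoxymethoxy)phenyl]-3-methylbutan-1-one | CC(C)CC(=O)c1c(O)cc(OCOC)cc1O | intermediate
5 | 1-[4-(methoxymethoxy)-2,6-bis(prop-2-en-1-yloxy)phenyl]-3-methylbutan-1-one | CC(C)CC(=O)c1c(OCC=C)cc(OCOC)cc1OCC=C | intermediate
6 | 1-[4-hydroxy-2,6-bis(prop-2-en-1-yloxy)phenyl]-3-methylbutan-1-one | CC(C)CC(=O)c1c(OCC=C)cc(O)cc1OCC=C | intermediate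
7 | 3-methyl-1-[2-phenyl-5,7-bis(prop-2-en-1-yloxy)-4H-1,3,2-benzodioxaborinin-6-yl]butan-1-one | CC(C)CC(=O)c1c(OCC=C)cc2OB(c3ccccc3)OCc2c1OCC=C | intermediate
8 | 1-[4-hydroxy-3-(hydroxymethyl)-2,6-bis(prop-2-en-1-yloxy)phenyl]-3-methylbutan-1-one | CC(C)CC(=O)c1c(OCC=C)cc(O)c(CO)c1OCC=C | intermediate
9 | 1,1'-(2,4,6-trihydroxy-1,3-phenylene)bis(N,N-dimethylmethaniminium) bis(dichlorophosphate) | C[N+](C)=Cc1c(O)cc(O)c(C=[N+](C)C)c1O.[O-]P(Cl)(Cl)=O.[O-]P(Cl)(Cl)=O | intermediate
10 | 2,4,6-trihydroxybenzene-1,3-dicarbaldehyde | O=Cc1c(O)cc(O)c(C=O)c1O | intermediate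
11 | 2,4,6-trihydroxy-5-iodobenzene-1,3-dicarbaldehyde | O=Cc1c(O)c(I)c(O)c(C=O)c1O | intermediate
12 | 3-methylbut-1-yne | CC(C)C#C | starting material
13 | 4,4,5,5-tetramethyl-2-[(1E)-3-methylbut-1-en-1-yl]-1,3,2-dioxaborolane | CC(C)/C=C/B1OC(C)(C)C(C)(C)O1 | intermediate
14 | 2,4,6-trihydroxy-5-[(1E)-3-methylbut-1-en-1-yl]benzene-1,3-dicarbaldehyde | CC(C)/C=C/c1c(O)c(C=O)c(O)c(C=O)c1O | intermediate
15 | 3-methyl-1-[3-methylidene-4-oxo-2,6-bis(prop-2-en-1-yloxy)cyclohexa-1,5-dien-1-yl]butan-1-one | CC(C)CC(=O)C1=C(OCC=C)C(=C)C(=O)C=C1OCC=C | intermediate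
16 | 2,4,6-trihydroxy-5-[(2R,3S)-6-(3-methylbutanoyl)-3-(propan-2-yl)-5,7-bis(prop-2-en-1-yloxy)-3,4-dihydro-2H-chromen-2-yl]benzene-1,3-dicarbaldehyde | CC(C)CC(=O)c1c(OCC=C)cc2c(c1OCC=C)C[C@@H](C(C)C)[C@H](c1c(O)c(C=O)c(O)c(C=O)c1O)O2 | intermediate
17 | 2,4,6-trihydroxy-5-[(2R,3S)-5,7-dihydroxy-6-(3-methylbutanoyl)-3-(propan-2-yl)-3,4-dihydro-2H-chromen-2-yl]benzene-1,3-dicarbaldehyde | CC(C)CC(=O)c1c(O)cc2c(c1O)C[C@@H](C(C)C)[C@H](c1c(O)c(C=O)c(O)c(C=O)c1O)O2 | target

**Step count and risks**
Total step count: 11. Longest linear sequence: 7 (steps 1, 2, 3, 4, 5, 10, 11).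

Steps most likely to fail:

Step 10. Face selection may be insufficient, because the methide carbon is unsubstituted and the acidic partner can drive a racemic background reaction; the quinone methide may also be consumed by self-condensation with the electron-rich ring of its precursor. Fallback: setting out from 8 and 14, the cycloaddition is run with an achiral acid ((PhO)2P(O)OH, CH2Cl2, rt). This should give the racemic trans adduct, that is 16 together with its mirror image 2,4,6-trihydroxy-5-[(2S,3R)-6-(3-methylbutanoyl)-3-(propan-2-yl)-5,7-bis(prop-2-en-1-yloxy)-3,4-dihydro-2H-chromen-2-yl]benzene-1,3-dicarbaldehyde F1. The antipodes are separated by preparative chromatography on a chiral stationary phase (cellulose tris(3,5-dimethylphenylcarbamate)), the configuration is assigned by crystallography or circular dichroism, and the route is rejoined at 16.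

Step 9. Protodeiodination and catalyst inhibition by the polyphenoxide may outrun the coupling under aqueous base. Fallback: setting out from 11, the three hydroxyls are capped (MOMCl, NaH, DMF, 0 °C) to give 5-iodo-2,4,6-tris(methoxymethoxy)benzene-1,3-dicarbaldehyde F2. A standard Suzuki–Miyaura coupling with 13 (Pd(dppf)Cl2, K2CO3, dioxane/H2O, 80 °C) then gives 2,4,6-tris(methoxymethoxy)-5-[(1E)-3-methylbut-1-en-1-yl]benzene-1,3-dicarbaldehyde F3. Mild acid (HCl cat., MeOH, 0 °C to rt) removes the chelation-activated acetals, and the route is rejoined at 14.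

Step 5. Over-hydroxymethylation, or incomplete release of the salicyl alcohol from boron with ionisation of the electron-rich benzylic alcohol, may erode the material. Fallback: setting out from 6, magnesium-mediated ortho-formylation (Casnati–Skattebøl: MgCl2, Et3N, (CH2O)n, MeCN, reflux) gives 6-hydroxy-3-(3-methylbutanoyl)-2,4-bis(prop-2-en-1-yloxy)benzaldehyde F4. Chemoselective reduction of the aldehyde in the presence of the hindered diortho-substituted ketone (NaBH4, THF/MeOH, −20 °C) rejoins the route at 8.

**Further compounds**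
F1 | step 10 | 2,4,6-trihydroxy-5-[(2S,3R)-6-(3-methylbutanoyl)-3-(propan-2-yl)-5,7-bis(prop-2-en-1-yloxy)-3,4-dihydro-2H-chromen-2-yl]benzene-1,3-dicarbaldehyde | CC(C)CC(=O)c1c(OCC=C)cc2c(c1OCC=C)C[C@H](C(C)C)[C@@H](c1c(O)c(C=O)c(O)c(C=O)c1O)O2
F2 | step 9 | 5-iodo-2,4,6-tris(methoxymethoxy)benzene-1,3-dicarbaldehyde | O=Cc1c(OCOC)c(C=O)c(OCOC)c(I)c1OCOC
F3 | step 9 | 2,4,6-tris(methoxymethoxy)-5-[(1E)-3-methylbut-1-en-1-yl]benzene-1,3-dicarbaldehyde | O=Cc1c(OCOC)c(C=O)c(OCOC)c(/C=C/C(C)C)c1OCOC
F4 | step 5 | 6-hydroxy-3-(3-methylbutanoyl)-2,4-bis(prop-2-en-1-yloxy)benzaldehyde | CC(C)CC(=O)c1c(OCC=C)cc(O)c(C=O)c1OCC=C
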